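- The last alder reading left 108 mM of the Q charged unaccounted for by X, with 168 mM of E beside it. Q was the limiting reagent, so I asked where that Q had gone.

| flask | E | Q | time |
|---|---|---|---|
| alder | 300 mM | 240 mM |  |
| larch | 180 mM | 120 mM |  |
| elm | 450 mM | 240 mM |  |
| birch | 900 mM | 79.0 mM | 8.8 min |

| alder run: time / min | alder run: [X] / mM | larch run: time / min | larch run: [X] / mM | elm run: time / min | elm run: [X] / mM |
|---|---|---|---|---|---|
| 1.3 | 56.9 | 1.3 | 20.4 | 1.3 | 76.5 |
| 2.5 | 83.6 | 2.5 | 33.9 | 2.5 | 116.2 |
| 3.8 | 106.0 | 3.8 | 40.8 | 3.8 | 139.1 |
| 5.0 | 115.7 | 5.0 | 46.6 | 5.0 | 149.8 |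
| 6.3 | 125.3 | 6.3 | 50.0 | 6.3 | 156.2 |
| 7.5 | 128.7 | 7.5 | 52.6 | 7.5 | 158.8 |
| 8.8 | 131.8 | 8.8 | 52.9 | 8.8 | 160.7 |

(readings scatter by 0.9 mM)

- Overall: E + Q -> X.
- Constant volume, constant temperature.
- Readings of a species count what is bound in complexes too.
- "The second partner" is Q.
- An order is taken over about fifteen percent of the charge, up and down.

- the exponent of [E] in the starting rate at the charge of the alder run (at the point where two percent of the E have become X) (one fixed amount of X, the same in the runs compared)
- the exponent of [Q] in the starting rate at the charge of the alder run (at the point where two percent of the E have become X)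
- X in the birch run at 8.8 min, as a share of the E charged

- I let two times compete for each Q: τc, the wait for capture by E, which shortens as [E] rises, and τl, the wait for some other exit, which I took to be independent of E. The share of Q becoming X is then s = τl/(τl+τc).
- Their ratio τl/τc I wrote as Ē/c, where Ē is the mean [E], the charge less half the X, and c is the [E] at which the two times are equal.
- The last readings gave c as 192 mM in alder, 195 mM in larch and 182 mM in elm, while the E charge went from 180 mM to 450 mM. So I froze c at their mean, 190 mM.
- For birch I took Ē as the charge less half the Q charged, 860 mM, which is larger than c. That gave s = 81.9%, so X was 64.7 mM, or 7.19% of the E charged.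
- The forecast, on different grounds from mine (“so the reaction is reversible”), gave orders of 1 in E and 0.85 in Q, and 7.3% for birch.
- The flask gave 1.0, 0.75 and 7.28%, each within the margin of the forecast.

    E + Q → X (1.308 L mol⁻¹ min⁻¹)
    E + 2 Q → X + Q (0.3336 L² mol⁻² min⁻¹)
    2 Q ⇌ Q2, settled at all times (2.910 L mol⁻¹)
    Q → Zu (0.2346 min⁻¹)

- The other exit was Q → Zu, and my frozen c of 190 mM had sent 14.3 mM of the birch Q past X; the birch run with that step taken away gives 8.78%. The order in Q at the alder charge came out at 0.75 because of the tying up of 2 Q as Q2: the alder run with that step taken away gives 1.1.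

The readings are simulated from invented constants; the scatter is artificial.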